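## Analysis of the target

Target 23 is a 2-aryl chroman. Ring A is fused to a dihydropyran ring (O1, C2, C3, C4) and carries hydroxyl groups at C5 and C7, a formyl group at C6 and hydrogen at C8. C2 bears ring B, a 3,5-diformyl-2,4,6-trihydroxyphenyl group, C3 an isopropyl group and C4 an isobutyl group. The three contiguous stereocentres are (2R,3R,4S): ring B and isopropyl are trans, isopropyl and isobutyl are cis. This is the relaxed diastereomer, because the C4 isobutyl group can stand pseudoaxial, away from the peri oxygen at C5, while the C2 and C3 substituents are equatorial. The sensitive parts are three aryl aldehydes chelated to phenols, five acidic phenols, and the C2–O1 bond, which is benzylic to ring B and can ionize. Ring B tolerates neither hydride reagents nor strong base, so it has to enter late. The difficulty is that the stereocentres sit on a hydrocarbon backbone with no heteroatom to direct a reagent, and that C4 is a congested benzylic centre, so absolute configuration has to be imported. The strategy rests on the fact that C2, C3 with its isopropyl group, C4 and the isobutyl chain are together the ten-carbon skeleton of lavandulol 1: C1 of 1 maps onto C2, its stereocentre onto C3, its allylic CH2 onto C4 and the rest of its prenyl group onto the isobutyl chain. Only the bonds C4–C4a (to ring A), C2–C1' (to ring B) and O1–C2 then remain to be made.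

## Retrosynthetic reasoning

**23 from 22.** The last disconnection is the two O–methyl bonds of ring A. Ring A has to travel as its bis-methyl ether because cation and hydride chemistry lie ahead of it. Both methoxy groups flank the C6 formyl group, so a chelation-assisted ether cleavage can address exactly these two and leave the ring oxygen O1 alone.

**22 from 17 and 19.** The C2–C1' bond is cut. C2 is then at the lactol oxidation level and ring B is the intact diformylated triphenol 19, whose only free ring carbon is the nucleophile. Cutting here brings in all five sensitive groups of ring B in one late step, after every reduction. The forward reaction must also correct C3: the lactol 17 still has the 3,4-trans arrangement, so acid has to take it through enol ether 20, reprotonate C3 on the face away from the isobutyl group (ion 21) and only then add 19 to C2.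

**17 from 16 from 15.** These are oxidation-level adjustments. The lactol comes from partial reduction of lactone 15; the aldehyde is reduced alongside and is restored by a benzylic oxidation.

**15 from 14.** The isobutyl chain is traced back to a 2-methylprop-1-enyl group, which is what an allyl cation closure leaves at C4.

**14 from 12 (through 13).** This is the key disconnection: the C4–C4a bond. It is cut because C4 then becomes the secondary terminus of a dimethylallyl cation and ring A, activated ortho and para by its methoxy groups, the nucleophile. The remaining ring bonds O1–C2 are an aryl ester that is trivial to make. The gain is the ring and the C4 stereocentre, which is relayed from C3. The forward reaction has to deliver C4 trans to the isopropyl group and must attack the secondary, not the tertiary, end of the cation.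

**12 from 10 and 11.** The ester C–O bond is cut, which gives the hydroxy acid 10 and the commercial phenol 11. Ring A thereby arrives with its formyl group and both oxygens in place, and no late formylation between C6 and C8 has to be controlled.

**10 from 1 (through 8, 7, 4, 3, 2).** The tertiary allylic alcohol of 10 is the prenyl alkene of 1 in transposed form; an epoxide and a selenide (4, 5, 6) carry out the transposition regiospecifically. The primary hydroxyl group is silylated (3) for this passage, because a free hydroxyl would open the epoxide to a five-membered cyclic ether. The isopropyl group comes from selective saturation of the isopropenyl group of 1 (2).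

**19 from 18.** Two formyl groups are removed from ring B, which leads back to the parent triphenol 18.

## Alternatives that were turned down

Alternative 1: The pyranone ring is cut at O1–C2 and C4–C4a. In the forward sense a Pechmann condensation joins a ring-A phenol bearing a methyl ester with keto ester A2, the Claisen self-condensation product of two C5 ester units, and gives coumarin A1.
- For it: A2 holds all ten aliphatic carbons and costs almost nothing, two bonds and the ring form in one step, and syn hydrogenation of C3=C4 would give the 3,4-cis relationship directly. On step count and material cost up to the bicyclic lactone it is stronger than the chosen route.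
- Against it: A1 has no stereocentre. All absolute configuration would have to come from enantioselective reduction of a tetrasubstituted, electron-rich, peri-hindered coumarin alkene that offers no handle to a catalyst. The condensation itself joins a ketone flanked by two branched groups with a ring carbon deactivated by an ester, and the ester must later become an aldehyde.
- Comparison: the chosen route is longer but takes the C4 configuration from the stereocentre of 1 through substrate control in the step 12 to 14.

Alternative 2: C2–C3 and C4–C4a are cut together. In the forward sense a chiral Brønsted acid ionizes a mixed acetal of ring A to an O-aryl oxocarbenium ion, the Z-diene A4 attacks it through its isopropyl-bearing terminus, and ring A traps the resulting allyl cation to give chroman A3.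
- For it: it is the most convergent plan. It sets C2, C3 and C4 and attaches the C2 aryl group in one step, and it ends in the same kind of ring closure by an allyl cation on ring A as the chosen route. On convergence and step count it is clearly stronger.
- Against it: the Z geometry of A4 must survive acid and must translate into 3,4-cis through a stepwise cationic path. Enantiocontrol would rest on ion pairing with an oxocarbenium ion that has no hydrogen-bond anchor. The ion forms only with an electron-rich aryl group, so ring B of A3 still needs two formylations and the molecule five ether cleavages.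
- Comparison: the chosen route gives up the single-step assembly for a configuration that is fixed by a purchased stereocentre, and it brings ring B in already formylated.

Alternative 3: O1–C8a and C4–C4a are cut. In the forward sense the alkoxide of a hydroxy enoate that carries ring B, C2 and C3 adds to a ring-A aryne, and the aryl anion so formed adds to the enoate β-carbon to give chroman A5.
- For it: neither bond to ring A depends on the nucleophilicity of ring A, which is the weak point of a Friedel–Crafts closure, and C2 and C3 can be set beforehand in open-chain chemistry. On that point it is stronger than the chosen route.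
- Against it: the aryne is unsymmetrical, so the site of alkoxide addition has to be controlled. C4 is set in an anionic closure with no clear bias. A5 carries an acetate arm where the isobutyl group belongs, so two carbons must be added in the presence of three aryl esters, which in turn must all be reduced to aldehydes.
- Comparison: in the chosen route the complete carbon skeleton, isobutyl chain included, arrives in 1, and only one redox correction follows the ring closure.

Key step: step 8

## Route

Remark on the chemistry: (R)-lavandulol 1 is assumed to be used in high enantiomeric purity; the route passes this purity on and cannot raise it. Chroman numbering (O1, C2, C3, C4, C4a, C5 to C8, C8a) is used for all bicyclic compounds and, as "future" positions, for their open-chain precursors.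

Step 1
Reactants: 1 (R)-lavandulol, (2R)-5-methyl-2-(prop-1-en-2-yl)hex-4-en-1-ol
Product: 2 (2R)-5-methyl-2-(propan-2-yl)hex-4-en-1-ol
Conditions: H2 (1 atm), RhCl(PPh3)3 (3 mol%), benzene/EtOH, rt
Reagents that add atoms: none
Why: Homogeneous hydrogenation with RhCl(PPh3)3 saturates the unhindered 1,1-disubstituted isopropenyl alkene far faster than the trisubstituted prenyl alkene; the stereocentre is not touched and no new one forms.

Step 2
Reactants: 2 (2R)-5-methyl-2-(propan-2-yl)hex-4-en-1-ol
Product: 3 tert-butyldimethyl{[(2R)-5-methyl-2-(propan-2-yl)hex-4-en-1-yl]oxy}silane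
Conditions: TBSCl, imidazole, DMF, rt
Reagents that add atoms: tert-butyldimethylsilyl chloride, CC(C)(C)[Si](C)(C)Cl
Why: Standard silylation of a primary alcohol; the silyl ether keeps the hydroxyl group from opening the epoxide of step 3 in a 5-exo cyclization.

Step 3
Reactants: 3 tert-butyldimethyl{[(2R)-5-methyl-2-(propan-2-yl)hex-4-en-1-yl]oxy}silane
Product: 4 tert-butyl{(2R)-2-[(3,3-dimethyloxiran-2-yl)methyl]-3-methylbutoxy}dimethylsilane (both epimers at the oxirane carbon)
Conditions: mCPBA, NaHCO3, CH2Cl2, 0 °C
Reagents that add atoms: 3-chloroperoxybenzoic acid, OOC(=O)c1cccc(Cl)c1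
Why: Prilezhaev epoxidation of the only alkene; the new oxirane stereocentre forms as a mixture, which does not matter because step 4 destroys it.

Step 4
Reactants: 4 tert-butyl{(2R)-2-[(3,3-dimethyloxiran-2-yl)methyl]-3-methylbutoxy}dimethylsilane
Product: 7 (3E,5S)-6-{[tert-butyl(dimethyl)silyl]oxy}-2-methyl-5-(propan-2-yl)hex-3-en-2-ol, via hydroxy selenide 5 (not isolated), via selenoxide 6 (not isolated)
Conditions: PhSeSePh, NaBH4, EtOH, rt → 70 °C; then THF, 30% H2O2, 0 °C → rt
Reagents that add atoms: none
Why: Sharpless-type transposition of an epoxide to an allylic alcohol: the selenolate opens the oxirane by SN2 attack at its secondary carbon, and the selenoxide formed on oxidation undergoes syn elimination. The elimination can only take a hydrogen from the CH2 next to the stereocentre, because the other neighbour is the fully substituted carbinol carbon, so the E alkene should result. The stereocentre keeps its geometry; its descriptor changes from R to S only because the vinyl group now outranks isopropyl.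

Step 5
Reactants: 7 (3E,5S)-6-{[tert-butyl(dimethyl)silyl]oxy}-2-methyl-5-(propan-2-yl)hex-3-en-2-ol
Product: 8 (2S,3E)-5-methyl-2-(propan-2-yl)hex-3-ene-1,5-diol
Conditions: n-Bu4NF, THF, 0 °C → rt
Reagents that add atoms: none
Why: Fluoride-mediated cleavage of the primary silyl ether; the tertiary allylic alcohol is stable under these non-acidic conditions.

Step 6
Reactants: 8 (2S,3E)-5-methyl-2-(propan-2-yl)hex-3-ene-1,5-diol
Product: 10 (2S,3E)-5-hydroxy-5-methyl-2-(propan-2-yl)hex-3-enoic acid, via hydroxy aldehyde 9 (not isolated)
Conditions: TEMPO (10 mol%), NaClO2, NaOCl (cat.), MeCN/NaH2PO4–Na2HPO4 buffer (pH 6.7), 35 °C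
Reagents that add atoms: sodium chlorite, [Na+].[O-]Cl=O
Why: TEMPO/chlorite oxidation (the chlorite variant of the Anelli oxidation) takes the primary alcohol through 9 to the acid, while the tertiary alcohol cannot be oxidized. The near-neutral buffer and the short lifetime of 9 should prevent epimerization of the allylic α-stereocentre and migration of the alkene into conjugation.

Step 7
Reactants: 10 (2S,3E)-5-hydroxy-5-methyl-2-(propan-2-yl)hex-3-enoic acid; 11 4-hydroxy-2,6-dimethoxybenzaldehyde
Product: 12 4-formyl-3,5-dimethoxyphenyl (2S,3E)-5-hydroxy-5-methyl-2-(propan-2-yl)hex-3-enoate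
Conditions: EDC·HCl, DMAP (10 mol%), CH2Cl2, 0 °C
Reagents that add atoms: none
Why: Steglich-type carbodiimide esterification of the acid with the acidic phenol; the tertiary alcohol is too hindered to compete and the E alkene rules out lactonization. Low temperature and only catalytic DMAP limit enolization of the doubly activated α-position.

Step 8
Reactants: 12 4-formyl-3,5-dimethoxyphenyl (2S,3E)-5-hydroxy-5-methyl-2-(propan-2-yl)hex-3-enoate
Product: 14 (3S,4S)-5,7-dimethoxy-4-(2-methylprop-1-en-1-yl)-2-oxo-3-(propan-2-yl)chromane-6-carbaldehyde (3,4-trans), via allyl cation 13 (not isolated)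
Conditions: BF3·OEt2 (0.3 equiv), CH2Cl2 (0.01 M), −40 → 0 °C
Reagents that add atoms: none
Why: The Lewis acid (and the strong protic acid it forms with the water released) ionizes the tertiary allylic alcohol to the dimethylallyl cation 13, whose other terminus is the future C4. The ring-A carbon ortho to the ester oxygen, which is also ortho to one methoxy group, para to the other and only meta to the formyl group, attacks this terminus, and proton loss gives 14; the two ortho carbons are equivalent, so no site selectivity on the arene is needed. The closest known reactions are the intramolecular Friedel–Crafts allylic alkylation of electron-rich arenes by allylic alcohols to benzo-fused six-membered rings and the acid-mediated closure of aryl 3-methylbut-2-enoates to 4,4-dimethylchroman-2-ones, which shows that a cation can close through an aryl ester tether. The pyranone ring closes in a 6-exo mode on the allyl cation, the alkene ending outside the ring; attack at the tertiary terminus would need an eight-membered ring around an E alkene and is excluded. The new stereocentre C4 is controlled by C3: in the reactive conformer the C3 hydrogen lies near the plane of the cation, where allylic strain is least, the ester tether reaches C4 from one face and the isopropyl group stands on the other, anti to the incoming arene, so isopropyl and the alkenyl group end up trans (both pseudoequatorial in a chair-like transition state). The step needs cyclization to outrun proton loss: loss toward the methyl groups is harmless because the diene reprotonates to 13, loss of the C3 proton is not, and high dilution, low temperature and a non-basic medium favour closure. Substoichiometric acid leaves most of the basic formyl group uncomplexed, so ring A keeps its nucleophilicity. Because C3 is erased in step 13, the trans/cis purity of 14 becomes the enantiomeric purity of 23; any cis isomer is to be removed by chromatography here and 14 kept away from base.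

Step 9
Reactants: 14 (3S,4S)-5,7-dimethoxy-4-(2-methylprop-1-en-1-yl)-2-oxo-3-(propan-2-yl)chromane-6-carbaldehyde
Product: 15 (3S,4S)-5,7-dimethoxy-4-(2-methylpropyl)-2-oxo-3-(propan-2-yl)chromane-6-carbaldehyde
Conditions: H2 (1 atm), [Ir(cod)(PCy3)(py)]PF6 (5 mol%), CH2Cl2, rt
Reagents that add atoms: none
Why: Homogeneous hydrogenation with the cationic iridium catalyst, which reduces hindered trisubstituted alkenes but neither aryl aldehydes nor benzylic C–O bonds, and is less prone than Pd/C to move the double bond toward C4. No stereocentre forms and C3 and C4 are untouched.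

Step 10
Reactants: 15 (3S,4S)-5,7-dimethoxy-4-(2-methylpropyl)-2-oxo-3-(propan-2-yl)chromane-6-carbaldehyde
Product: 16 (3S,4S)-6-(hydroxymethyl)-5,7-dimethoxy-4-(2-methylpropyl)-3-(propan-2-yl)chroman-2-ol (both anomers)
Conditions: i-Bu2AlH (2.5 equiv), CH2Cl2, −78 °C; aq. potassium sodium tartrate (KNaC4H4O6)
Reagents that add atoms: none
Why: Partial hydride reduction of an aryl lactone to the lactol, which is reliable for dihydrocoumarins at low temperature. The aldehyde is reduced alongside, which is accepted and corrected in step 11; the anomeric mixture at C2 is irrelevant because C2 is ionized in step 13.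

Step 11
Reactants: 16 (3S,4S)-6-(hydroxymethyl)-5,7-dimethoxy-4-(2-methylpropyl)-3-(propan-2-yl)chroman-2-ol
Product: 17 (3S,4S)-2-hydroxy-5,7-dimethoxy-4-(2-methylpropyl)-3-(propan-2-yl)chromane-6-carbaldehyde (both anomers)
Conditions: MnO2 (activated, excess), CH2Cl2, rt
Reagents that add atoms: none
Why: MnO2 oxidation is selective for the electron-rich benzylic alcohol; the aliphatic lactol is not activated toward this oxidant.

Step 12
Reactants: 18 phloroglucinol (benzene-1,3,5-triol)
Product: 19 2,4,6-trihydroxybenzene-1,3-dicarbaldehyde (2,4-diformylphloroglucinol)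
Conditions: POCl3 (2.2 equiv), DMF (2.2 equiv), 1,4-dioxane, 0 °C → rt; then H2O
Reagents that add atoms: N,N-dimethylformamide, CN(C)C=O; water, O
Why: Twofold Vilsmeier–Haack formylation; each formyl group deactivates the ring further, so two equivalents of reagent should stop the reaction before the third formylation.

Step 13
Reactants: 17 (3S,4S)-2-hydroxy-5,7-dimethoxy-4-(2-methylpropyl)-3-(propan-2-yl)chromane-6-carbaldehyde; 19 2,4,6-trihydroxybenzene-1,3-dicarbaldehyde
Product: 22 (2R,3R,4S)-2-(3,5-diformyl-2,4,6-trihydroxyphenyl)-5,7-dimethoxy-4-(2-methylpropyl)-3-(propan-2-yl)chromane-6-carbaldehyde, via enol ether 20 (not isolated), via cis oxocarbenium ion 21 (not isolated)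
Conditions: 19 (2 equiv), TsOH·H2O (20 mol%), (CF3)2CHOH/CH2Cl2, rt → 40 °C
Reagents that add atoms: none
Why: Acid-catalysed dehydrative Friedel–Crafts arylation of a lactol through its cyclic oxocarbenium ion, the manifold by which phenols and 2-deoxy lactols give aryl C-glycosides, here with the single free ring carbon of 19 as nucleophile. Because 19 is a weak nucleophile, proton loss to enol ether 20 and reprotonation outrun arylation: in 20 the C4 isobutyl group is held pseudoaxial by the C3 isopropyl and C5 methoxy groups, so the proton enters C3 from the opposite face and gives the 3,4-cis ion 21 (C3 becomes R). In 21 both alkyl groups stand on one face, so 19 adds to C2 from the other and sets C2 (R) trans to isopropyl; an ion that still has the 3,4-trans arrangement is shielded on both faces and should react more slowly (Curtin–Hammett), and the product is also the thermodynamically preferred diastereomer.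

Step 14
Reactants: 22 (2R,3R,4S)-2-(3,5-diformyl-2,4,6-trihydroxyphenyl)-5,7-dimethoxy-4-(2-methylpropyl)-3-(propan-2-yl)chromane-6-carbaldehyde
Product: 23 (2R,3R,4S)-2-(3,5-diformyl-2,4,6-trihydroxyphenyl)-5,7-dihydroxy-4-(2-methylpropyl)-3-(propan-2-yl)chromane-6-carbaldehyde (CNP0328914.1)
Conditions: BCl3 (8 equiv), CH2Cl2, −78 °C → rt; then aq. HCl
Reagents that add atoms: none
Why: Chelation-assisted Lewis-acid cleavage of aryl methyl ethers: both methoxy groups are ortho to the C6 formyl group, which delivers boron to them, whereas the ring oxygen O1 is para to it and not activated. The stereocentres take no part.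

## Compound list

1 | (R)-lavandulol, (2R)-5-methyl-2-(prop-1-en-2-yl)hex-4-en-1-ol | OC[C@H](CC=C(C)C)C(C)=C | starting material
2 | (2R)-5-methyl-2-(propan-2-yl)hex-4-en-1-ol | OC[C@H](CC=C(C)C)C(C)C | intermediate
3 | tert-butyldimethyl{[(2R)-5-methyl-2-(propan-2-yl)hex-4-en-1-yl]oxy}silane | CC(C)(C)[Si](C)(C)OC[C@H](CC=C(C)C)C(C)C | intermediate
4 | tert-butyl{(2R)-2-[(3,3-dimethyloxiran-2-yl)methyl]-3-methylbutoxy}dimethylsilane, both epimers at the oxirane carbon | CC(C)(C)[Si](C)(C)OC[C@H](CC1OC1(C)C)C(C)C | intermediate
5 | (5R)-6-{[tert-butyl(dimethyl)silyl]oxy}-2-methyl-3-(phenylselanyl)-5-(propan-2-yl)hexan-2-ol, both epimers at C3 | CC(C)(C)[Si](C)(C)OC[C@H](CC([Se]c1ccccc1)C(C)(C)O)C(C)C | intermediate (not isolated)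
6 | (5R)-6-{[tert-butyl(dimethyl)silyl]oxy}-2-methyl-3-(phenylseleninyl)-5-(propan-2-yl)hexan-2-ol | CC(C)(C)[Si](C)(C)OC[C@H](CC([Se](=O)c1ccccc1)C(C)(C)O)C(C)C | intermediate (not isolated)
7 | (3E,5S)-6-{[tert-butyl(dimethyl)silyl]oxy}-2-methyl-5-(propan-2-yl)hex-3-en-2-ol | CC(C)(C)[Si](C)(C)OC[C@H](/C=C/C(C)(C)O)C(C)C | intermediate
8 | (2S,3E)-5-methyl-2-(propan-2-yl)hex-3-ene-1,5-diol | OC[C@H](/C=C/C(C)(C)O)C(C)C | intermediate
9 | (2S,3E)-5-hydroxy-5-methyl-2-(propan-2-yl)hex-3-enal | O=C[C@H](/C=C/C(C)(C)O)C(C)C | intermediate (not isolated)
10 | (2S,3E)-5-hydroxy-5-methyl-2-(propan-2-yl)hex-3-enoic acid | OC(=O)[C@H](/C=C/C(C)(C)O)C(C)C | intermediate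
11 | 4-hydroxy-2,6-dimethoxybenzaldehyde | COc1cc(O)cc(OC)c1C=O | starting material
12 | 4-formyl-3,5-dimethoxyphenyl (2S,3E)-5-hydroxy-5-methyl-2-(propan-2-yl)hex-3-enoate | O=C(Oc1cc(OC)c(C=O)c(OC)c1)[C@H](/C=C/C(C)(C)O)C(C)C | intermediate
13 | allyl cation from 12, (3E,5S)-6-(4-formyl-3,5-dimethoxyphenoxy)-2-methyl-6-oxo-5-(propan-2-yl)hex-3-en-2-ylium | O=C(Oc1cc(OC)c(C=O)c(OC)c1)[C@H](/C=C/[C+](C)C)C(C)C | intermediate (not isolated)
14 | (3S,4S)-5,7-dimethoxy-4-(2-methylprop-1-en-1-yl)-2-oxo-3-(propan-2-yl)chromane-6-carbaldehyde, 3,4-trans | CC(C)=C[C@@H]1c2c(cc(OC)c(C=O)c2OC)OC(=O)[C@H]1C(C)C | intermediate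
15 | (3S,4S)-5,7-dimethoxy-4-(2-methylpropyl)-2-oxo-3-(propan-2-yl)chromane-6-carbaldehyde | CC(C)C[C@@H]1c2c(cc(OC)c(C=O)c2OC)OC(=O)[C@H]1C(C)C | intermediate
16 | (3S,4S)-6-(hydroxymethyl)-5,7-dimethoxy-4-(2-methylpropyl)-3-(propan-2-yl)chroman-2-ol, both anomers | CC(C)C[C@@H]1c2c(cc(OC)c(CO)c2OC)OC(O)[C@H]1C(C)C | intermediate
17 | (3S,4S)-2-hydroxy-5,7-dimethoxy-4-(2-methylpropyl)-3-(propan-2-yl)chromane-6-carbaldehyde, both anomers | CC(C)C[C@@H]1c2c(cc(OC)c(C=O)c2OC)OC(O)[C@H]1C(C)C | intermediate
18 | phloroglucinol, benzene-1,3,5-triol | Oc1cc(O)cc(O)c1 | starting material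
19 | 2,4,6-trihydroxybenzene-1,3-dicarbaldehyde | O=Cc1c(O)cc(O)c(C=O)c1O | intermediate
20 | (4S)-5,7-dimethoxy-4-(2-methylpropyl)-3-(propan-2-yl)-4H-chromene-6-carbaldehyde | CC(C)C[C@@H]1c2c(cc(OC)c(C=O)c2OC)OC=C1C(C)C | intermediate (not isolated)
21 | (3R,4S)-6-formyl-5,7-dimethoxy-4-(2-methylpropyl)-3-(propan-2-yl)-3,4-dihydrochromenylium, 3,4-cis | CC(C)C[C@@H]1c2c(cc(OC)c(C=O)c2OC)[O+]=C[C@@H]1C(C)C | intermediate (not isolated)
22 | (2R,3R,4S)-2-(3,5-diformyl-2,4,6-trihydroxyphenyl)-5,7-dimethoxy-4-(2-methylpropyl)-3-(propan-2-yl)chromane-6-carbaldehyde | CC(C)C[C@@H]1c2c(cc(OC)c(C=O)c2OC)O[C@@H](c2c(O)c(C=O)c(O)c(C=O)c2O)[C@@H]1C(C)C | intermediate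
23 | (2R,3R,4S)-2-(3,5-diformyl-2,4,6-trihydroxyphenyl)-5,7-dihydroxy-4-(2-methylpropyl)-3-(propan-2-yl)chromane-6-carbaldehyde | CC(C)C[C@@H]1c2c(cc(O)c(C=O)c2O)O[C@@H](c2c(O)c(C=O)c(O)c(C=O)c2O)[C@@H]1C(C)C | target

## Step count and least certain steps

Total step count: 14. Longest linear sequence: 13 steps (steps 1 to 11, 13 and 14, from 1 to 23); step 12 is a one-step side branch.

**Step 8 (key step).**
- What may go wrong: the cation may lose the C3 proton irreversibly before ring A attacks, because ring closure needs the aryl ester in its less favoured lactone-like conformation and the ring carries an electron-withdrawing, Lewis-basic formyl group. Acyl transfer to the tertiary oxygen with loss of the phenol is a second escape. Incomplete facial selectivity would lower the enantiomeric purity of everything downstream.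
- Fallback (from 10, returning at 16): acid 10 is esterified with methyl 4-hydroxy-2,6-dimethoxybenzoate F1 (EDC·HCl, DMAP) to give 3,5-dimethoxy-4-(methoxycarbonyl)phenyl (2S,3E)-5-hydroxy-5-methyl-2-(propan-2-yl)hex-3-enoate F2. Its ester group is twisted out of the ring plane by the two ortho methoxy groups, binds acid less strongly and deactivates ring A less. The same acid-mediated closure should give methyl (3S,4S)-5,7-dimethoxy-4-(2-methylprop-1-en-1-yl)-2-oxo-3-(propan-2-yl)chromane-6-carboxylate F3. Hydrogenation as in step 9 gives methyl (3S,4S)-5,7-dimethoxy-4-(2-methylpropyl)-2-oxo-3-(propan-2-yl)chromane-6-carboxylate F4, and excess i-Bu2AlH (−78 → −40 °C) reduces lactone and ester together to 16.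

**Step 13.**
- What may go wrong: C–C bond formation may be too slow because 19 is a strongly deactivated nucleophile, so that self-condensation of the lactol or of the enol ether takes over. Arylation before C3 has epimerized would give the wrong diastereomer.
- Fallback (from 17, returning at 22): 17 is treated under the same acid with an excess of the far more nucleophilic phloroglucinol 18 to give (2R,3R,4S)-5,7-dimethoxy-4-(2-methylpropyl)-3-(propan-2-yl)-2-(2,4,6-trihydroxyphenyl)chromane-6-carbaldehyde F5. Vilsmeier–Haack diformylation (POCl3, DMF) of its free triphenol ring, which is much more reactive than ring A, then gives 22.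

**Step 14.**
- What may go wrong: ether cleavage may stall after the first methyl group, since the boron chelate then occupies the formyl oxygen. Prolonged exposure to the Lewis acid may ionize the C2–O1 bond and scramble C2.
- Fallback (from 22, returning at 23): BCl3 in small excess (−78 → 0 °C) is used only for the first, chelation-controlled cleavage, expected at the more hindered 5-methoxy group, to give (2R,3R,4S)-2-(3,5-diformyl-2,4,6-trihydroxyphenyl)-5-hydroxy-7-methoxy-4-(2-methylpropyl)-3-(propan-2-yl)chromane-6-carbaldehyde F6. The remaining methoxy group, ortho to the formyl group, is then removed by nucleophilic SN2 demethylation with LiCl in DMF at 120 °C to give 23.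

**Step 9.**
- What may go wrong: the aldehyde may inhibit the catalyst, or the double bond may migrate toward C4 before it is reduced, which would scramble C4.
- Fallback (from 14, returning at 16): the order of steps 9 and 10 is reversed. i-Bu2AlH (−78 °C) first gives (3S,4S)-6-(hydroxymethyl)-5,7-dimethoxy-4-(2-methylprop-1-en-1-yl)-3-(propan-2-yl)chroman-2-ol F7, which has no aldehyde. Hydroxyl-directed hydrogenation with [Ir(cod)(PCy3)(py)]PF6 then gives 16.

**Step 7.**
- What may go wrong: activation of an acid whose α-hydrogen is also allylic may cause partial epimerization or migration of the alkene into conjugation.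
- Fallback (from 2, returning at 12): the ester is made before the alkene is transposed. TEMPO/NaClO2 oxidation of 2 gives (2R)-5-methyl-2-(propan-2-yl)hex-4-enoic acid F8, and EDC·HCl/DMAP coupling with 11 gives 4-formyl-3,5-dimethoxyphenyl (2R)-5-methyl-2-(propan-2-yl)hex-4-enoate F9, which has no β,γ-alkene. A Schenck ene reaction with singlet oxygen (O2, tetraphenylporphyrin, light, CH2Cl2) gives 4-formyl-3,5-dimethoxyphenyl (2S,3E)-5-hydroperoxy-5-methyl-2-(propan-2-yl)hex-3-enoate F10, which PPh3 reduces in the same flask to 12. The regioisomeric ene product forms alongside, is expected to lactonize and is removed by chromatography. This path is three steps shorter but is expected to lose a substantial part of the material to the regioisomer.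

## Further compounds

F1 | step 8 | methyl 4-hydroxy-2,6-dimethoxybenzoate | COC(=O)c1c(OC)cc(O)cc1OC
F2 | step 8 | 3,5-dimethoxy-4-(methoxycarbonyl)phenyl (2S,3E)-5-hydroxy-5-methyl-2-(propan-2-yl)hex-3-enoate | O=C(Oc1cc(OC)c(C(=O)OC)c(OC)c1)[C@H](/C=C/C(C)(C)O)C(C)C
F3 | step 8 | methyl (3S,4S)-5,7-dimethoxy-4-(2-methylprop-1-en-1-yl)-2-oxo-3-(propan-2-yl)chromane-6-carboxylate | CC(C)=C[C@@H]1c2c(cc(OC)c(C(=O)OC)c2OC)OC(=O)[C@H]1C(C)C
F4 | step 8 | methyl (3S,4S)-5,7-dimethoxy-4-(2-methylpropyl)-2-oxo-3-(propan-2-yl)chromane-6-carboxylate | CC(C)C[C@@H]1c2c(cc(OC)c(C(=O)OC)c2OC)OC(=O)[C@H]1C(C)C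
F5 | step 13 | (2R,3R,4S)-5,7-dimethoxy-4-(2-methylpropyl)-3-(propan-2-yl)-2-(2,4,6-trihydroxyphenyl)chromane-6-carbaldehyde | CC(C)C[C@@H]1c2c(cc(OC)c(C=O)c2OC)O[C@@H](c2c(O)cc(O)cc2O)[C@@H]1C(C)C
F6 | step 14 | (2R,3R,4S)-2-(3,5-diformyl-2,4,6-trihydroxyphenyl)-5-hydroxy-7-methoxy-4-(2-methylpropyl)-3-(propan-2-yl)chromane-6-carbaldehyde | CC(C)C[C@@H]1c2c(cc(OC)c(C=O)c2O)O[C@@H](c2c(O)c(C=O)c(O)c(C=O)c2O)[C@@H]1C(C)C
F7 | step 9 | (3S,4S)-6-(hydroxymethyl)-5,7-dimethoxy-4-(2-methylprop-1-en-1-yl)-3-(propan-2-yl)chroman-2-ol | CC(C)=C[C@@H]1c2c(cc(OC)c(CO)c2OC)OC(O)[C@H]1C(C)C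
F8 | step 7 | (2R)-5-methyl-2-(propan-2-yl)hex-4-enoic acid | OC(=O)[C@H](CC=C(C)C)C(C)C
F9 | step 7 | 4-formyl-3,5-dimethoxyphenyl (2R)-5-methyl-2-(propan-2-yl)hex-4-enoate | O=C(Oc1cc(OC)c(C=O)c(OC)c1)[C@H](CC=C(C)C)C(C)C
F10 | step 7 | 4-formyl-3,5-dimethoxyphenyl (2S,3E)-5-hydroperoxy-5-methyl-2-(propan-2-yl)hex-3-enoate | O=C(Oc1cc(OC)c(C=O)c(OC)c1)[C@H](/C=C/C(C)(C)OO)C(C)C
A1 | alternative 1 | methyl 5,7-dimethoxy-4-(2-methylpropyl)-2-oxo-3-(propan-2-yl)-2H-chromene-6-carboxylate | COC(=O)c1c(OC)cc2oc(=O)c(C(C)C)c(CC(C)C)c2c1OC
A2 | alternative 1 | methyl 5-methyl-3-oxo-2-(propan-2-yl)hexanoate | COC(=O)C(C(C)C)C(=O)CC(C)C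
A3 | alternative 2 | (2R,3R,4S)-5,7-dimethoxy-4-(2-methylprop-1-en-1-yl)-3-(propan-2-yl)-2-(2,4,6-trimethoxyphenyl)chromane-6-carbaldehyde | CC(C)=C[C@@H]1c2c(cc(OC)c(C=O)c2OC)O[C@@H](c2c(OC)cc(OC)cc2OC)[C@@H]1C(C)C
A4 | alternative 2 | (4Z)-2,6-dimethylhepta-2,4-diene | CC(C)=C/C=C\C(C)C
A5 | alternative 3 | methyl (2R,3R,4S)-2-[3,5-bis(methoxycarbonyl)-2,4,6-trimethoxyphenyl]-5,7-dimethoxy-4-(2-methoxy-2-oxoethyl)-3-(propan-2-yl)chromane-6-carboxylate | COC(=O)C[C@@H]1c2c(cc(OC)c(C(=O)OC)c2OC)O[C@@H](c2c(OC)c(C(=O)OC)c(OC)c(C(=O)OC)c2OC)[C@@H]1C(C)C
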